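**Retrosynthetic overview**

- Target ← acid removal of two aryl MOM ethers and one TES ether ← 5,8-bis(MOM) quinone ← para-oxidation of 1-naphthols ← rhodium-catalysed opening of a 1,4-epoxy-1,4-dihydronaphthalene.
- The strategy rests on ring B: its four carbons C1–C4 sit between C8a and C4a, carry oxygen at C1 and C4 and the side chain at C2. That is a 3-substituted furan bonded through its 2- and 5-carbons (C1, C4) to a benzyne that brings ring A with its C5 and C8 oxygens.
- Key disconnection: C8a–C1 and C4a–C4, by Diels–Alder addition of 3,6-bis(methoxymethoxy)benzyne to the (R)-3-furyl carbinol ester.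
- Furan partner: 3-lithiofuran plus a Weinreb amide gives the ketone; oxazaborolidine reduction sets the (R) centre; esterification with the TES-protected hydroxy acid follows. Aryne partner: hydroquinone → bis-MOM ether → ortho-hydroxylation → carbamate-directed silylation → triflate.
- Ring order: ring A arrives intact from hydroquinone; ring B is the only ring formed (step 11) and is then aromatised and oxidised to the quinone.

Key step: step 11

Remark: the cycloadduct is carried on as the mixture of its two bridgehead diastereomers and the two regioisomeric naphthols are not separated, since all of them converge on one quinone.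

**Route**

Step 1
Reactants: 1 hydroquinone
Product: 2 1,4-bis(methoxymethoxy)benzene
Conditions: NaH, MOMCl, DMF, 0 °C → rt
Reagents that add atoms: chloromethyl methyl ether, COCCl
Why: Double O-alkylation of the bis-phenoxide by the reactive α-chloro ether (Williamson ether synthesis) should give the bis-MOM ether, whose acetal oxygens later direct lithiation and come off under mild acid.

Step 2
Reactants: 2 1,4-bis(methoxymethoxy)benzene
Product: 5 2,5-bis(methoxymethoxy)phenol, via aryllithium 3 (not isolated), via lithium aryltrimethoxyborate 4 (not isolated)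
Conditions: n-BuLi, TMEDA, THF, 0 °C; B(OMe)3, −78 °C → rt; H2O2, aq. NaOH, 0 °C
Reagents that add atoms: hydrogen peroxide, OO
Why: MOM-directed ortho-metalation (all four ring C–H bonds are equivalent), borylation and peroxide oxidation of the C–B bond with 1,2-aryl shift from boron to oxygen is the standard ortho-hydroxylation of an aryl ether.

Step 3
Reactants: 5 2,5-bis(methoxymethoxy)phenol
Product: 6 2,5-bis(methoxymethoxy)phenyl N-isopropylcarbamate
Conditions: i-PrNCO, Et3N (cat.), CH2Cl2, rt
Reagents that add atoms: isopropyl isocyanate, CC(C)N=C=O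
Why: Base-catalysed addition of the phenol to the isocyanate (carbamoylation) should give the N-monosubstituted carbamate, which is a strong directing group and is removable by E1cB cleavage.

Step 4
Reactants: 6 2,5-bis(methoxymethoxy)phenyl N-isopropylcarbamate
Product: 10 3,6-bis(methoxymethoxy)-2-(trimethylsilyl)phenyl N-isopropylcarbamate, via N-silyl carbamate 7 (not isolated), via ortho-lithiated N-silyl carbamate 8 (not isolated), via N,C-bis(trimethylsilyl) carbamate 9 (not isolated)
Conditions: TMSOTf, TMEDA, Et2O, 0 °C → rt; n-BuLi (2.2 equiv), TMEDA, −78 °C; TMSCl, −78 °C → rt; sat. aq. NH4Cl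
Reagents that add atoms: chlorotrimethylsilane, C[Si](C)(C)Cl
Why: In situ N-silylation masks the N–H, so carbamate-directed ortho-metalation should occur at the one C–H flanked by the carbamate and a MOM ether, the aryllithium is silylated by TMSCl, and the labile N–Si bond is lost on the mild work-up, which spares the MOM ethers.

Step 5
Reactants: 10 3,6-bis(methoxymethoxy)-2-(trimethylsilyl)phenyl N-isopropylcarbamate
Product: 12 3,6-bis(methoxymethoxy)-2-(trimethylsilyl)phenyl trifluoromethanesulfonate, via silyl phenoxide 11 (not isolated)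
Conditions: Et2NH, DBU, MeCN, 40 °C; then PhNTf2, rt
Reagents that add atoms: N-phenylbis(trifluoromethanesulfonimide), O=S(=O)(N(c1ccccc1)S(=O)(=O)C(F)(F)F)C(F)(F)F
Why: DBU removes the N–H proton and the carbamate fragments by E1cB to the phenoxide and isopropyl isocyanate (scavenged by Et2NH as a urea), and the phenoxide is O-triflated in the same pot, the usual one-pot route to ortho-silylaryl triflates.

Step 6
Reactants: 13 4-methylpent-3-enoic acid
Product: 15 N-methoxy-N,4-dimethylpent-3-enamide, via acyl imidazole 14 (not isolated)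
Conditions: CDI, CH2Cl2, 0 °C → rt; then MeNHOMe·HCl, rt
Reagents that add atoms: N,O-dimethylhydroxylamine hydrochloride, CNOC.Cl
Why: Acyl imidazole formation and aminolysis (Weinreb amide synthesis) under near-neutral conditions should keep the β,γ-alkene out of conjugation.

Step 7
Reactants: 16 3-bromofuran; 15 N-methoxy-N,4-dimethylpent-3-enamide
Product: 19 1-(furan-3-yl)-4-methylpent-3-en-1-one, via furan-3-yllithium 17 (not isolated), via tetrahedral lithium adduct 18 (not isolated)
Conditions: n-BuLi, THF, −78 °C; then 15, −78 °C; sat. aq. NH4Cl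
Reagents that add atoms: none
Why: Bromine–lithium exchange at −78 °C gives 3-lithiofuran without isomerisation to the 2-lithio isomer, and its addition to the Weinreb amide stops at the chelated tetrahedral adduct, so only the ketone should form on quench (Weinreb ketone synthesis).

Step 8
Reactants: 19 1-(furan-3-yl)-4-methylpent-3-en-1-one
Product: 21 (R)-1-(furan-3-yl)-4-methylpent-3-en-1-ol, via catechol borate ester 20 (not isolated)
Conditions: (S)-2-methyl-CBS-oxazaborolidine (20 mol %), catecholborane, toluene, −78 °C; MeOH, then aq. NaOH wash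
Reagents that add atoms: none
Why: Corey–Bakshi–Shibata reduction, in which the (S)-oxazaborolidine binds the ketone with the furyl ring as the large group and delivers hydride to the Si face, should set the (R)-carbinol, while catecholborane at −78 °C leaves the trisubstituted alkene untouched.

Step 9
Reactants: 22 3-hydroxy-3-methylbutanoic acid
Product: 24 3-methyl-3-(triethylsilyloxy)butanoic acid, via bis-silyl compound 23 (not isolated)
Conditions: TESOTf (2.3 equiv), 2,6-lutidine, CH2Cl2, 0 °C; then K2CO3, THF/H2O, 0 °C; work-up at pH 5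
Reagents that add atoms: triethylsilyl trifluoromethanesulfonate, CC[Si](CC)(CC)OS(=O)(=O)C(F)(F)F
Why: The silyl triflate silylates the hindered tertiary alcohol and the acid, and only the labile silyl ester is hydrolysed by mild aqueous base (silyl ether protection), leaving the tertiary TES ether.

Step 10
Reactants: 21 (R)-1-(furan-3-yl)-4-methylpent-3-en-1-ol; 24 3-methyl-3-(triethylsilyloxy)butanoic acid
Product: 25 (R)-1-(furan-3-yl)-4-methylpent-3-en-1-yl 3-methyl-3-(triethylsilyloxy)butanoate
Conditions: DCC, DMAP (cat.), CH2Cl2, 0 °C → rt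
Reagents that add atoms: none
Why: Steglich esterification acylates the secondary alcohol at oxygen, so the C–O bond of the stereocentre is not touched and the (R) configuration is retained.

Step 11
Reactants: 12 3,6-bis(methoxymethoxy)-2-(trimethylsilyl)phenyl trifluoromethanesulfonate; 25 (R)-1-(furan-3-yl)-4-methylpent-3-en-1-yl 3-methyl-3-(triethylsilyloxy)butanoate
Product: 27 (R)-1-[5,8-bis(methoxymethoxy)-1,4-dihydro-1,4-epoxynaphthalen-2-yl]-4-methylpent-3-en-1-yl 3-methyl-3-(triethylsilyloxy)butanoate (both bridgehead diastereomers), via aryne 26 (not isolated)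
Conditions: CsF, MeCN, rt; 12 (1.2 equiv) added slowly
Reagents that add atoms: none
Why: Fluoride attacks silicon in 12 and triflate leaves from the neighbouring carbon, releasing the symmetric 3,6-bis(methoxymethoxy)benzyne 26, which the furan of 25 captures across its 2- and 5-carbons in a concerted, suprafacial [4+2] cycloaddition (aryne Diels–Alder reaction). The closest known reaction type is the trapping of 3,6-dialkoxybenzynes, generated from ortho-silylaryl triflates, by furans to give 1,4-epoxy-1,4-dihydronaphthalenes. Ring B is closed in this intermolecular cycloaddition mode, with C8a–C1 and C4a–C4 formed together and the furan oxygen becoming the 1,4-bridge. The two new bridgehead stereocentres are cis by the geometry of the bridge; which furan face reacts relative to the (R)-carbinol centre is not controlled and need not be, because both bridgeheads become sp2 carbons in steps 12 and 13 while the carbinol centre is a spectator. The step needs chemoselectivity for the furan diene over the prenyl alkene (ene reaction) and the ester, which the much faster furan trapping, the slow addition of 12 and the sparingly soluble CsF (low stationary aryne concentration) should secure; regioselectivity does not arise because the aryne is symmetric.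

Step 12
Reactants: 27 (R)-1-[5,8-bis(methoxymethoxy)-1,4-dihydro-1,4-epoxynaphthalen-2-yl]-4-methylpent-3-en-1-yl 3-methyl-3-(triethylsilyloxy)butanoate
Product: 28 (R)-1-[1-hydroxy-5,8-bis(methoxymethoxy)naphthalen-2-yl]-4-methylpent-3-en-1-yl 3-methyl-3-(triethylsilyloxy)butanoate together with 29 (R)-1-[4-hydroxy-5,8-bis(methoxymethoxy)naphthalen-2-yl]-4-methylpent-3-en-1-yl 3-methyl-3-(triethylsilyloxy)butanoate (regioisomers carried on as a mixture)
Conditions: [Rh(CO)2Cl]2 (2.5 mol %), 1,2-dichloroethane, 60 °C
Reagents that add atoms: none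
Why: Transition-metal-catalysed isomerisation of a 7-oxabenzonorbornadiene to a 1-naphthol, in which monovalent rhodium inserts into a strained bridgehead allylic C–O bond and hydride shift plus tautomerisation aromatise ring B under neutral conditions that spare the MOM and TES ethers; either C–O bond may break because both naphthols lead to the same quinone, and the bridgehead stereocentres are erased while the carbinol centre is not involved.

Step 13
Reactants: 28 and 29 (mixture of naphthols from step 12)
Product: 30 (R)-1-[5,8-bis(methoxymethoxy)-1,4-dioxo-1,4-dihydronaphthalen-2-yl]-4-methylpent-3-en-1-yl 3-methyl-3-(triethylsilyloxy)butanoate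
Conditions: ON(SO3K)2, KH2PO4 buffer, acetone/H2O, 0 °C → rt
Reagents that add atoms: potassium nitrosodisulfonate (Fremy's salt), [K+].[K+].[O]N(S(=O)(=O)[O-])S(=O)(=O)[O-]
Why: Teuber oxidation, in which the nitroxide radical abstracts the phenolic hydrogen and a second equivalent adds at the free para carbon C4, should give the same 2-substituted 1,4-quinone from either naphthol in a buffered neutral medium that spares the acetals, the silyl ether, the ester and the alkene.

Step 14
Reactants: 30 (R)-1-[5,8-bis(methoxymethoxy)-1,4-dioxo-1,4-dihydronaphthalen-2-yl]-4-methylpent-3-en-1-yl 3-methyl-3-(triethylsilyloxy)butanoate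
Product: 31 beta-HIVS, (R)-1-(5,8-dihydroxy-1,4-dioxo-1,4-dihydronaphthalen-2-yl)-4-methylpent-3-en-1-yl 3-hydroxy-3-methylbutanoate
Conditions: 2 M aq. HCl, THF, 0 °C → rt, in the dark
Reagents that add atoms: none
Why: Acid hydrolysis of the two aryl MOM acetals (assisted by the peri carbonyl groups) and of the TES ether should unveil the naphthazarin and the tertiary alcohol, while the ester next to the electron-poor quinone ring does not ionise, so the (R) centre is retained.

**Compound list**

1 | hydroquinone | Oc1ccc(O)cc1 | starting material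
2 | 1,4-bis(methoxymethoxy)benzene | COCOc1ccc(OCOC)cc1 | intermediate
3 | [2,5-bis(methoxymethoxy)phenyl]lithium | [Li]c1cc(OCOC)ccc1OCOC | intermediate
4 | lithium [2,5-bis(methoxymethoxy)phenyl]trimethoxyborate | [Li+].CO[B-](OC)(OC)c1cc(OCOC)ccc1OCOC | intermediate
5 | 2,5-bis(methoxymethoxy)phenol | COCOc1ccc(OCOC)c(O)c1 | intermediate
6 | 2,5-bis(methoxymethoxy)phenyl N-isopropylcarbamate | COCOc1ccc(OCOC)c(OC(=O)NC(C)C)c1 | intermediate
7 | 2,5-bis(methoxymethoxy)phenyl N-isopropyl-N-(trimethylsilyl)carbamate | COCOc1ccc(OCOC)c(OC(=O)N(C(C)C)[Si](C)(C)C)c1 | intermediate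
8 | 2-lithio-3,6-bis(methoxymethoxy)phenyl N-isopropyl-N-(trimethylsilyl)carbamate | COCOc1ccc(OCOC)c(OC(=O)N(C(C)C)[Si](C)(C)C)c1[Li] | intermediate
9 | 3,6-bis(methoxymethoxy)-2-(trimethylsilyl)phenyl N-isopropyl-N-(trimethylsilyl)carbamate | COCOc1ccc(OCOC)c(OC(=O)N(C(C)C)[Si](C)(C)C)c1[Si](C)(C)C | intermediate
10 | 3,6-bis(methoxymethoxy)-2-(trimethylsilyl)phenyl N-isopropylcarbamate | COCOc1ccc(OCOC)c(OC(=O)NC(C)C)c1[Si](C)(C)C | intermediate
11 | 3,6-bis(methoxymethoxy)-2-(trimethylsilyl)phenol (present as its DBU-H phenoxide) | COCOc1ccc(OCOC)c(O)c1[Si](C)(C)C | intermediate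
12 | 3,6-bis(methoxymethoxy)-2-(trimethylsilyl)phenyl trifluoromethanesulfonate | COCOc1ccc(OCOC)c(OS(=O)(=O)C(F)(F)F)c1[Si](C)(C)C | intermediate
13 | 4-methylpent-3-enoic acid | CC(C)=CCC(O)=O | starting material
14 | 1-(imidazol-1-yl)-4-methylpent-3-en-1-one | CC(C)=CCC(=O)n1ccnc1 | intermediate
15 | N-methoxy-N,4-dimethylpent-3-enamide | CC(C)=CCC(=O)N(C)OC | intermediate
16 | 3-bromofuran | Brc1ccoc1 | starting material
17 | furan-3-yllithium | [Li]c1ccoc1 | intermediate
18 | lithium 1-(furan-3-yl)-1-[methoxy(methyl)amino]-4-methylpent-3-en-1-olate (racemic at the hemiaminal carbon) | CC(C)=CCC([O-])(N(C)OC)c1ccoc1.[Li+] | intermediate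
19 | 1-(furan-3-yl)-4-methylpent-3-en-1-one | CC(C)=CCC(=O)c1ccoc1 | intermediate
20 | 2-{[(1R)-1-(furan-3-yl)-4-methylpent-3-en-1-yl]oxy}-1,3,2-benzodioxaborole | CC(C)=CC[C@@H](OB1Oc2ccccc2O1)c1ccoc1 | intermediate
21 | (R)-1-(furan-3-yl)-4-methylpent-3-en-1-ol | CC(C)=CC[C@@H](O)c1ccoc1 | intermediate
22 | 3-hydroxy-3-methylbutanoic acid | CC(C)(O)CC(O)=O | starting material
23 | triethylsilyl 3-methyl-3-(triethylsilyloxy)butanoate | CC[Si](CC)(CC)OC(=O)CC(C)(C)O[Si](CC)(CC)CC | intermediate
24 | 3-methyl-3-(triethylsilyloxy)butanoic acid | CC[Si](CC)(CC)OC(C)(C)CC(O)=O | intermediate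
25 | (R)-1-(furan-3-yl)-4-methylpent-3-en-1-yl 3-methyl-3-(triethylsilyloxy)butanoate | CC(C)=CC[C@@H](OC(=O)CC(C)(C)O[Si](CC)(CC)CC)c1ccoc1 | intermediate
26 | 3,6-bis(methoxymethoxy)benzyne | COCOC1=CC=C(OCOC)C#C1 | intermediate
27 | (R)-1-[5,8-bis(methoxymethoxy)-1,4-dihydro-1,4-epoxynaphthalen-2-yl]-4-methylpent-3-en-1-yl 3-methyl-3-(triethylsilyloxy)butanoate (mixture of the two cis-bridged bridgehead diastereomers; one shown) | O1[C@H]2C([C@@H](CC=C(C)C)OC(=O)CC(C)(C)O[Si](CC)(CC)CC)=C[C@@H]1c1c(OCOC)ccc(OCOC)c12 | intermediate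
28 | (R)-1-[1-hydroxy-5,8-bis(methoxymethoxy)naphthalen-2-yl]-4-methylpent-3-en-1-yl 3-methyl-3-(triethylsilyloxy)butanoate | CC(C)=CC[C@@H](OC(=O)CC(C)(C)O[Si](CC)(CC)CC)c1ccc2c(OCOC)ccc(OCOC)c2c1O | intermediate
29 | (R)-1-[4-hydroxy-5,8-bis(methoxymethoxy)naphthalen-2-yl]-4-methylpent-3-en-1-yl 3-methyl-3-(triethylsilyloxy)butanoate | CC(C)=CC[C@@H](OC(=O)CC(C)(C)O[Si](CC)(CC)CC)c1cc(O)c2c(OCOC)ccc(OCOC)c2c1 | intermediate
30 | (R)-1-[5,8-bis(methoxymethoxy)-1,4-dioxo-1,4-dihydronaphthalen-2-yl]-4-methylpent-3-en-1-yl 3-methyl-3-(triethylsilyloxy)butanoate | CC(C)=CC[C@@H](OC(=O)CC(C)(C)O[Si](CC)(CC)CC)C1=CC(=O)c2c(OCOC)ccc(OCOC)c2C1=O | intermediate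
31 | beta-HIVS, (R)-1-(5,8-dihydroxy-1,4-dioxo-1,4-dihydronaphthalen-2-yl)-4-methylpent-3-en-1-yl 3-hydroxy-3-methylbutanoate | CC(C)=CC[C@@H](OC(=O)CC(C)(C)O)C1=CC(=O)c2c(O)ccc(O)c2C1=O | target

**Step count**

Total: 14 steps. Longest linear sequence: 9 steps (steps 1–5, then 11–14); the furan branch is 8 steps (6, 7, 8, 10, 11–14).

**Steps most likely to fail**

Step 12 (bridge opening). The side-chain ester is allylic in 27 and ortho-hydroxybenzylic in 28. It may ionise, either at the catalyst or by loss of carboxylate to an ortho-quinone methide, in competition with isomerisation and with the following oxidation, and the stereocentre would be lost. The fallback sets out from 21 and returns at 30. It carries the carbinol oxygen as a silyl ether, which is no leaving group, and acylates only once the quinone exists. Alcohol 21 is silylated (TBSCl, imidazole, DMF) to (R)-tert-butyl{[1-(furan-3-yl)-4-methylpent-3-en-1-yl]oxy}dimethylsilane F1. Cycloaddition of F1 with 12 (CsF, MeCN, as in step 11) should give the silyl ether cycloadduct F2. [Rh(CO)2Cl]2 should open F2 to the 2-substituted 1-naphthol silyl ether F3 and its 3-substituted regioisomer F4. ON(SO3K)2 oxidises both to the silyloxy quinone F5. HF·pyridine in THF frees the quinone carbinol F6 while the aryl MOM ethers stay. Steglich esterification of F6 with 24 (DCC, DMAP, CH2Cl2) gives 30.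

Step 11 (aryne cycloaddition). Fluoride may cleave the tertiary triethylsilyl ether, after which the freed alkoxide can add to the aryne or the β-oxido ester can fragment. The aryne may also be diverted by an ene reaction with the prenyl group once the furan runs low. The fallback sets out from 21 and returns at 27. It runs the cycloaddition before the ester and its silyl ether are in the molecule. Alcohol 21 is protected (TIPSOTf, 2,6-lutidine, CH2Cl2) as (R)-{[1-(furan-3-yl)-4-methylpent-3-en-1-yl]oxy}tri(propan-2-yl)silane F7. Cycloaddition of F7 with 12 (CsF, MeCN) should give the TIPS ether cycloadduct F8. TBAF in THF removes the silyl group to give the carbinol cycloadduct F9. Esterification of F9 with 24 (DCC, DMAP) gives 27.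

Step 13 (oxidation to the quinone). Coupling of the bulky nitroxide radical at the para carbon C4 may be slow, since C4 is peri to a MOM ether and in 29 is also flanked by the side chain. Oxidation would then be diverted to the free ortho position and give an ortho-quinone. The fallback sets out from the mixture of 28 and 29 and returns at 31. It uses a two-electron oxidation by trivalent iodine, PhI(OAc)2 (2.2 equiv) in MeOH at 0 °C, in which the small nucleophile methanol attacks the para carbon of the phenoxenium ion. This should give the quinone monoketal (R)-1-[4,4-dimethoxy-5,8-bis(methoxymethoxy)-1-oxo-1,4-dihydronaphthalen-2-yl]-4-methylpent-3-en-1-yl 3-methyl-3-(triethylsilyloxy)butanoate F10 from 28 and the isomeric monoketal (R)-1-[1,1-dimethoxy-5,8-bis(methoxymethoxy)-4-oxo-1,4-dihydronaphthalen-2-yl]-4-methylpent-3-en-1-yl 3-methyl-3-(triethylsilyloxy)butanoate F11 from 29. The aqueous HCl/THF conditions of step 14 then hydrolyse the ketal together with the MOM and TES ethers, so both monoketals give 31 directly without passing through 30.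

**Further compounds**

F1 | step 12 | (R)-tert-butyl{[1-(furan-3-yl)-4-methylpent-3-en-1-yl]oxy}dimethylsilane | CC(C)=CC[C@@H](O[Si](C)(C)C(C)(C)C)c1ccoc1
F2 | step 12 | (R)-{1-[5,8-bis(methoxymethoxy)-1,4-dihydro-1,4-epoxynaphthalen-2-yl]-4-methylpent-3-en-1-yl}oxy(tert-butyl)dimethylsilane (both bridgehead diastereomers; one shown) | O1[C@H]2C([C@@H](CC=C(C)C)O[Si](C)(C)C(C)(C)C)=C[C@@H]1c1c(OCOC)ccc(OCOC)c12
F3 | step 12 | (R)-2-{1-[(tert-butyldimethylsilyl)oxy]-4-methylpent-3-en-1-yl}-5,8-bis(methoxymethoxy)naphthalen-1-ol | CC(C)=CC[C@@H](O[Si](C)(C)C(C)(C)C)c1ccc2c(OCOC)ccc(OCOC)c2c1O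
F4 | step 12 | (R)-3-{1-[(tert-butyldimethylsilyl)oxy]-4-methylpent-3-en-1-yl}-5,8-bis(methoxymethoxy)naphthalen-1-ol | CC(C)=CC[C@@H](O[Si](C)(C)C(C)(C)C)c1cc(O)c2c(OCOC)ccc(OCOC)c2c1
F5 | step 12 | (R)-2-{1-[(tert-butyldimethylsilyl)oxy]-4-methylpent-3-en-1-yl}-5,8-bis(methoxymethoxy)naphthalene-1,4-dione | CC(C)=CC[C@@H](O[Si](C)(C)C(C)(C)C)C1=CC(=O)c2c(OCOC)ccc(OCOC)c2C1=O
F6 | step 12 | (R)-2-(1-hydroxy-4-methylpent-3-en-1-yl)-5,8-bis(methoxymethoxy)naphthalene-1,4-dione | CC(C)=CC[C@@H](O)C1=CC(=O)c2c(OCOC)ccc(OCOC)c2C1=O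
F7 | step 11 | (R)-{[1-(furan-3-yl)-4-methylpent-3-en-1-yl]oxy}tri(propan-2-yl)silane | CC(C)=CC[C@@H](O[Si](C(C)C)(C(C)C)C(C)C)c1ccoc1
F8 | step 11 | (R)-{1-[5,8-bis(methoxymethoxy)-1,4-dihydro-1,4-epoxynaphthalen-2-yl]-4-methylpent-3-en-1-yl}oxytri(propan-2-yl)silane (both bridgehead diastereomers; one shown) | O1[C@H]2C([C@@H](CC=C(C)C)O[Si](C(C)C)(C(C)C)C(C)C)=C[C@@H]1c1c(OCOC)ccc(OCOC)c12
F9 | step 11 | (R)-1-[5,8-bis(methoxymethoxy)-1,4-dihydro-1,4-epoxynaphthalen-2-yl]-4-methylpent-3-en-1-ol (both bridgehead diastereomers; one shown) | O1[C@H]2C([C@@H](CC=C(C)C)O)=C[C@@H]1c1c(OCOC)ccc(OCOC)c12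
F10 | step 13 | (R)-1-[4,4-dimethoxy-5,8-bis(methoxymethoxy)-1-oxo-1,4-dihydronaphthalen-2-yl]-4-methylpent-3-en-1-yl 3-methyl-3-(triethylsilyloxy)butanoate | CC(C)=CC[C@@H](OC(=O)CC(C)(C)O[Si](CC)(CC)CC)C1=CC(OC)(OC)c2c(OCOC)ccc(OCOC)c2C1=O
F11 | step 13 | (R)-1-[1,1-dimethoxy-5,8-bis(methoxymethoxy)-4-oxo-1,4-dihydronaphthalen-2-yl]-4-methylpent-3-en-1-yl 3-methyl-3-(triethylsilyloxy)butanoate | CC(C)=CC[C@@H](OC(=O)CC(C)(C)O[Si](CC)(CC)CC)C1=CC(=O)c2c(OCOC)ccc(OCOC)c2C1(OC)OC
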